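**Assumptions:** The target has no stereocenters (it is achiral), so there is no absolute configuration to set. I assume the Larock-type heteroannulation places the aryl group at C2 (next to O) and the methyl at C3, as is usual for aryl/alkyl alkynes.

## Retrosynthetic overview
1. Ocophyllal B (**5**) is a 2-aryl-3-methylbenzofuran. Disconnect the furan ring at C2–O and C3–C3a (Larock-type Pd heteroannulation) to give an o-iodophenol and an aryl–propyne.
2. The o-iodophenol is 5-iodovanillin (**4**). Its CHO, OMe and OH already sit where the target needs them (5-CHO, 7-OMe, 7a-O).
3. The alkyne, 1-propynyl-3,4,5-trimethoxybenzene (**3**), comes from 5-iodo-1,2,3-trimethoxybenzene (**1**) and a propynyl nucleophile (**2**) by Negishi-type coupling.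
4. The only ring formed is the furan, in the last step.

## Route

**Step 1**
Reactants: **1** 5-iodo-1,2,3-trimethoxybenzene; **2** 1-propynylmagnesium bromide
Product: **3** 1-(prop-1-yn-1-yl)-3,4,5-trimethoxybenzene
Conditions: **2** (1.3 equiv) then ZnCl₂ (1.3 equiv), THF, 0 °C to rt; add **1** and Pd(PPh₃)₄ (5 mol%), 60 °C
Reagents that add atoms: none beyond the reactants (ZnCl₂ only transmetalates and the propynyl group comes from **2**)
Why: Negishi (Sonogashira-type sp–sp² coupling via the propynylzinc) joins the aryl iodide to the propynyl group. Transmetalation to zinc avoids Grignard side reactions, and no stereocenter is formed.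

**Step 2**
Reactants: **4** 5-iodovanillin (4-hydroxy-3-iodo-5-methoxybenzaldehyde); **3**
Product: **5** Ocophyllal B, 7-methoxy-3-methyl-2-(3,4,5-trimethoxyphenyl)benzofuran-5-carbaldehyde
Conditions: Pd(OAc)₂ (5 mol%), Na₂CO₃ (3 equiv), LiCl (1 equiv), DMF, 100 °C; **3** used in excess (1.5–2 equiv)
Reagents that add atoms: none
Why: Larock heteroannulation. Oxidative addition of the Ar–I bond is followed by syn-carbopalladation of the alkyne. The aryl carbon bonds to the methyl-bearing alkyne carbon, and Pd ends up on the carbon bearing the larger aryl group. The phenoxide then closes onto that carbon (C–O reductive elimination) to give the 2-aryl-3-methylbenzofuran. The aldehyde and the four methyl ethers are inert to these mild basic Pd conditions. No stereocenter is generated.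

## Checks performed
- **Target match:** Product **5** has O1, C2 bearing 3,4,5-(MeO)₃C₆H₂, C3–Me, C5–CHO and C7–OMe. This matches COc1cc(-c2oc3c(OC)cc(C=O)cc3c2C)cc(OC)c1OC, and the molecule is achiral.
- **Atom balance for step 2:** **3** (C₁₂H₁₄O₃) + **4** (C₈H₇IO₃) − HI = C₂₀H₂₀O₆, which is the formula of **5**.
- **Atom balance for step 1:** **1** + propynyl − I gives **3**.
- **Functional groups:** The aldehyde, aryl methyl ethers and free phenol are compatible with both steps. The phenol is the nucleophile that closes the ring.
- **Stereochemistry:** There are no stereocenters to set or scramble.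

## Compound list
1 | 5-iodo-1,2,3-trimethoxybenzene | COc1cc(I)cc(OC)c1OC | starting material
2 | 1-propynylmagnesium bromide | CC#C[Mg]Br | starting material
3 | 1-(prop-1-yn-1-yl)-3,4,5-trimethoxybenzene | COc1cc(C#CC)cc(OC)c1OC | intermediate
4 | 5-iodovanillin (4-hydroxy-3-iodo-5-methoxybenzaldehyde) | COc1cc(C=O)cc(I)c1O | starting material
5 | Ocophyllal B | COc1cc(-c2oc3c(OC)cc(C=O)cc3c2C)cc(OC)c1OC | target (achiral)

## Summary
- **Total steps:** 2
- **Longest linear sequence:** 2 steps (**1** → **3** → **5**)

**Steps most likely to fail (with fallbacks):** The route has only two steps, so the third item below is a sub-operation within step 1.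
1. **Step 2, Larock regioselectivity and yield** (wrong C2/C3 orientation, or alkyne oligomerization with the electron-poor phenol). Fallback: Sonogashira coupling of **4** with 3,4,5-trimethoxyphenylacetylene and CuI- or Pd-mediated 5-endo cyclization to the 2-arylbenzofuran. Then do C3 iodination (NIS) and Pd-catalyzed methylation (MeB(OH)₂ Suzuki or Me₃Al/Negishi).
2. **Step 1, propynylzinc coupling** (incomplete transmetalation, homocoupling). Fallback: Sonogashira of **1** with propyne gas (PdCl₂(PPh₃)₂, CuI, Et₃N, sealed tube). Alternatively, couple **1** with TMS-acetylene, desilylate, and methylate the terminal alkyne (n-BuLi, MeI).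
3. **Step 1, in-situ formation of the propynylzinc reagent** (the Grignard/ZnCl₂ transmetalation step). Fallback: use the pre-formed alkyne route via Ohira–Bestmann homologation of 3,4,5-trimethoxybenzaldehyde, then n-BuLi/MeI, which avoids organometallic coupling at the aryl iodide.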